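The rate constants were set for the occasion; no experiment stands behind them.

Late in a run of this scheme the reading depends on when free by-product appeared, since step one needs it and makes more of it.

    substrate + reagent + by-product → target + 2 by-product (k1 = 2.7 /M²/h, Ea1 = 52.0 kJ/mol)
    substrate + reagent → target + by-product (k2 = 0.0036 /M/h, Ea2 = 100 kJ/mol)
    base + by-product ⇌ salt, settled at all times (K3 = 4800 /M, ΔH3 = −58.0 kJ/mol)
    (constants at 35 °C)

- midnight: substrate 0.25 M; reagent 1.05 equiv; base 0.0500 equiv; temperature 35 °C; time 2.5 d
- spring: substrate 0.25 M; reagent 1.05 equiv; base 0.0500 equiv; temperature 60 °C; time 2.5 d

- which of these there is most of at the end, counted by the substrate in it, midnight (substrate / target)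
- which of these there is most of at the end, counted by the substrate in it, spring (substrate / target)
- final amount of the leader among these, as a percentage of the substrate charged, in midnight
- final amount of the leader among these, as a percentage of the substrate charged, in spring

My own reckoning builds the flask up one process at a time. Step two by itself is slow in midnight: substrate has a half-life of 31 d by it, longer than the 2.5 d allowed, and it converts 5.67 % of the charge. Adding step one, autocatalysis overtakes step two once c(by-product) passes the crossover level 0.00133 M, and by-product then multiplies at 0.177 /h.

Adding base, each by-product goes into salt, so step two must first make as much by-product as there is base. That takes 2.20 d, the base-clearing time: the charge of base divided by the rate of step two at charged concentrations, or induction period. It falls just short of the time allowed. Free by-product reaches the crossover earlier, at 1.91 d, with base still partly unbound.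

Growth from there at charged concentrations gives 17.8 % target. Putting that depletion back into the growth rate and going round once more gives 10.4 %, which overstates the slowing. So midnight stays with substrate at 89.6 %.

In spring the constants become 12.4 /M²/h and 0.0673 /M/h, so the base-clearing time shrinks to 0.118 d, far below the time allowed. Adding the growth up to the substrate level puts the start of the tail at 0.314 d. In the tail, by-product is roughly constant and reagent exceeds substrate by the fixed excess, so the decay constant is 0.0368 /h. That leaves 0.850 % substrate, so spring gives target at 99.1 %.

The forecast names substrate at 85 % for midnight and target at 99.3 % for spring, where “the induction period lasts only hours and the reaction runs essentially to completion”.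

The simulation gives substrate at 88.2 % in midnight and target at 99.1 % in spring, so the forecast stands.

In midnight, the base-clearing time puts free base at 43.2 % after 1.25 d, and the flask holds 43.1 %. Substrate leads midnight at the asked time through binding and time acting together: without the binding, target reaches 82.1 % instead of 11.8 %, and at tenfold time it reaches 99.9 %. Target in spring moves out of the margin on its answer with reagent down at 0.940 equiv.

Read spring at 25 h: the tail, started at 0.314 d, the base-clearing time plus the growth, gives 94.4 % target. The computed reading is 94.2 %.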